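**Retrosynthetic overview** (target locants: C1 and C4 = ArCH–O, C3 and C6 = OCH2, C3a = C–OH, C6a = CH; ring A = C3a–C4–O5–C6–C6a, ring B = C1–O2–C3–C3a–C6a)
1. Target ⇐ bicyclic α-hydroxy lactone (C3 still C=O) by lactone-to-ether reduction; its C4–H ⇐ aryl hemiketal by ionic hydrogenation, hydride on the convex face putting the C4 aryl endo.
2. Hemiketal lactone ⇐ β-keto lactone by enolate hydroxylation at C3a (anti to the CH2OH arm) and ring–chain closure of ring A.
3. Key disconnection C3a–C6a: a β-keto ester enolate (C3a) alkylates the internal carbon of a tethered terminal epoxide (C6a). C6a is the α-carbon of the C6–O function used with inverted, electrophilic (a2, enolonium-type) polarity, so two α-carbons are joined, with inversion at C6a.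
4. Epoxy β-keto ester ⇐ erythro epoxy alcohol (Sharpless kinetic resolution of the aryl vinyl carbinol from veratraldehyde) + ethyl 3,4-dimethoxybenzoylacetate.
5. Ring order: ring B (as lactone) forms in the key step, ring A closes directly afterwards as the hemiketal.

Reading of the target: (1R,3aR,4R,6aS); cis-fused, 3a-OH cis to H-6a, C1 aryl exo (cis to H-6a), C4 aryl endo (trans to 3a-OH). Assumption: ethyl 3-(3,4-dimethoxyphenyl)-3-oxopropanoate is bought.

**Step 1**
Reactants: 1 3,4-dimethoxybenzaldehyde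
Product: 2 rac-1-(3,4-dimethoxyphenyl)prop-2-en-1-ol
Conditions: CH2=CHMgBr (1.2 equiv), THF, 0 °C; then H2O
Reagents that add atoms: vinylmagnesium bromide, C=C[Mg]Br
Why: Grignard 1,2-addition to an aryl aldehyde; the carbinol is made racemic on purpose because the next step resolves it.

**Step 2**
Reactants: 2 rac-1-(3,4-dimethoxyphenyl)prop-2-en-1-ol
Product: 3 (S)-(3,4-dimethoxyphenyl)[(2R)-oxiran-2-yl]methanol
Conditions: Ti(OiPr)4 (0.2 equiv), L-(+)-diisopropyl tartrate (0.25 equiv), tBuOOH (0.5 equiv, anhydrous), 4 Å MS, CH2Cl2, −20 °C, stopped near 50% conversion; unreacted (S)-2 removed by chromatography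
Reagents that add atoms: tert-butyl hydroperoxide, CC(C)(C)OO
Why: Sharpless kinetic-resolution epoxidation: with the L-(+)-tartrate the (R)-carbinol is the matched, fast enantiomer and gives the erythro epoxy alcohol (oxirane carbon R, carbinol S by priority change), which fixes future C1 and, after inversion, C6a.

**Step 3**
Reactants: 3 (S)-(3,4-dimethoxyphenyl)[(2R)-oxiran-2-yl]methanol, 4 ethyl 3-(3,4-dimethoxyphenyl)-3-oxopropanoate
Product: 5 (S)-(3,4-dimethoxyphenyl)[(2R)-oxiran-2-yl]methyl 3-(3,4-dimethoxyphenyl)-3-oxopropanoate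
Conditions: 4 (1.3 equiv), toluene, 4 Å MS, 105 °C, ethanol removed continuously, no added acid or base
Reagents that add atoms: none
Why: thermal transesterification of a β-keto ester through its acylketene under neutral conditions, so the epoxide survives and no bond to a stereocentre is made or broken.

**Step 4**
Reactants: 5 (S)-(3,4-dimethoxyphenyl)[(2R)-oxiran-2-yl]methyl 3-(3,4-dimethoxyphenyl)-3-oxopropanoate
Product: 8 (3R,3aS,6aS)-6,6a-dihydroxy-3,6-bis(3,4-dimethoxyphenyl)tetrahydro-1H,3H-furo[3,4-c]furan-1-one (cyclic hemiketal; both C6 epimers), via keto lactone enolate 6 (not isolated), via open hydroxy ketone 7 (not isolated)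
Conditions: Cs2CO3 (1.2 equiv), DMF, 0 → 40 °C; then −30 °C, 3-phenyl-2-(phenylsulfonyl)oxaziridine (1.2 equiv); AcOH quench at −30 °C
Reagents that add atoms: 3-phenyl-2-(phenylsulfonyl)oxaziridine, O=S(=O)(c1ccccc1)N1OC1c1ccccc1
Why: Proposed new method: the soft β-keto ester enolate (future C3a) opens the tethered terminal epoxide at its internal carbon (future C6a) by 5-exo-tet SN2 with inversion, the oxirane carbon serving as an a2 (enolonium-type) electrophile so that two α-carbons are joined and the trans C1/C6a lactone results; the released alkoxide is protonated by the acidic β-keto lactone, whose enolate shields the lactone from translactonisation, the oxaziridine then hydroxylates that enolate anti to the adjacent CH2OH arm (OH cis to H-6a, aroyl cis to CH2OH) and the γ-hydroxy ketone closes to the cis-fused hemiketal; the closest known reaction types are the Stork epoxide–carbanion (epoxynitrile-type) cyclisation and the Davis enolate hydroxylation.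

**Step 5**
Reactants: 8 (3R,3aS,6aS)-6,6a-dihydroxy-3,6-bis(3,4-dimethoxyphenyl)tetrahydro-1H,3H-furo[3,4-c]furan-1-one
Product: 9 (3R,3aS,6R,6aS)-6a-hydroxy-3,6-bis(3,4-dimethoxyphenyl)tetrahydro-1H,3H-furo[3,4-c]furan-1-one
Conditions: Et3SiH (3 equiv), BF3·OEt2 (2 equiv, promoter), CH2Cl2/MeCN, −40 → −20 °C; aq. NaHCO3
Reagents that add atoms: none
Why: ionic hydrogenation of an aryl hemiketal (as in C-aryl glycoside synthesis): both epimers give the same aryl-stabilised oxocarbenium, which takes hydride on the convex face of the cis-fused bicycle (the face of the tertiary OH), leaving the aryl endo and trans to that OH (6R here, C4 of the target), while the lactone is inert at this temperature.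

**Step 6**
Reactants: 9 (3R,3aS,6R,6aS)-6a-hydroxy-3,6-bis(3,4-dimethoxyphenyl)tetrahydro-1H,3H-furo[3,4-c]furan-1-one
Product: 10 (3R,3aS,6R,6aS)-3,6-bis(3,4-dimethoxyphenyl)tetrahydro-1H,3H-furo[3,4-c]furan-1,6a-diol (lactol; both C1 anomers)
Conditions: iBu2AlH (3.0 equiv), CH2Cl2, −78 °C; aq. KNaC4H4O6
Reagents that add atoms: none
Why: half-reduction of a γ-lactone with diisobutylaluminium hydride stops at the tetrahedral aluminium lactolate at −78 °C (one extra equivalent is taken by the tertiary OH) and touches no stereocentre of the final product.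

**Step 7**
Reactants: 10 (3R,3aS,6R,6aS)-3,6-bis(3,4-dimethoxyphenyl)tetrahydro-1H,3H-furo[3,4-c]furan-1,6a-diol
Product: 11 (1R,3aR,4R,6aS)-1,4-bis(3,4-dimethoxyphenyl)tetrahydro-1H,3H-furo[3,4-c]furan-3a-ol
Conditions: Et3SiH (3 equiv), BF3·OEt2 (1.5 equiv, promoter), CH2Cl2, −78 → −50 °C, 30 min; aq. NaHCO3 at −50 °C
Reagents that add atoms: none
Why: lactol deoxygenation by ionic hydrogenation through the unsubstituted oxocarbenium creates no new stereocentre, and the low temperature keeps the acid-labile endo benzylic ether from ionising or epimerising.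

**Compound list**
1 | 3,4-dimethoxybenzaldehyde | COc1ccc(C=O)cc1OC | starting material
2 | rac-1-(3,4-dimethoxyphenyl)prop-2-en-1-ol (racemic) | C=CC(O)c1ccc(OC)c(OC)c1 | intermediate
3 | (S)-(3,4-dimethoxyphenyl)[(2R)-oxiran-2-yl]methanol | O[C@@H](c1ccc(OC)c(OC)c1)[C@H]1CO1 | intermediate
4 | ethyl 3-(3,4-dimethoxyphenyl)-3-oxopropanoate | CCOC(=O)CC(=O)c1ccc(OC)c(OC)c1 | starting material
5 | (S)-(3,4-dimethoxyphenyl)[(2R)-oxiran-2-yl]methyl 3-(3,4-dimethoxyphenyl)-3-oxopropanoate | O=C(CC(=O)c1ccc(OC)c(OC)c1)O[C@@H](c1ccc(OC)c(OC)c1)[C@H]1CO1 | intermediate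
6 | (4S,5R)-3-(3,4-dimethoxybenzoyl)-5-(3,4-dimethoxyphenyl)-4-(hydroxymethyl)oxolan-2-one (present as its enolate; C3 not fixed) | O=C1O[C@@H](c2ccc(OC)c(OC)c2)[C@H](CO)C1C(=O)c1ccc(OC)c(OC)c1 | intermediate
7 | (3S,4S,5R)-3-(3,4-dimethoxybenzoyl)-5-(3,4-dimethoxyphenyl)-3-hydroxy-4-(hydroxymethyl)oxolan-2-one | O=C1O[C@@H](c2ccc(OC)c(OC)c2)[C@H](CO)[C@]1(O)C(=O)c1ccc(OC)c(OC)c1 | intermediate
8 | (3R,3aS,6aS)-6,6a-dihydroxy-3,6-bis(3,4-dimethoxyphenyl)tetrahydro-1H,3H-furo[3,4-c]furan-1-one (C6 hemiketal epimers) | COc1ccc(C2(O)OC[C@H]3[C@H](c4ccc(OC)c(OC)c4)OC(=O)[C@@]23O)cc1OC | intermediate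
9 | (3R,3aS,6R,6aS)-6a-hydroxy-3,6-bis(3,4-dimethoxyphenyl)tetrahydro-1H,3H-furo[3,4-c]furan-1-one | COc1ccc([C@H]2OC[C@H]3[C@H](c4ccc(OC)c(OC)c4)OC(=O)[C@@]23O)cc1OC | intermediate
10 | (3R,3aS,6R,6aS)-3,6-bis(3,4-dimethoxyphenyl)tetrahydro-1H,3H-furo[3,4-c]furan-1,6a-diol (C1 anomers) | COc1ccc([C@H]2OC[C@H]3[C@H](c4ccc(OC)c(OC)c4)OC(O)[C@@]23O)cc1OC | intermediate
11 | (1R,3aR,4R,6aS)-1,4-bis(3,4-dimethoxyphenyl)tetrahydro-1H,3H-furo[3,4-c]furan-3a-ol | COc1ccc([C@H]2OC[C@H]3[C@H](c4ccc(OC)c(OC)c4)OC[C@@]23O)cc1OC | target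

**Totals**
Total steps: 7. Longest linear sequence: 7 (1 to 11; compound 4 is bought and enters at step 3).

**Three steps most likely to fail, with fallbacks**

Step 2 is at risk because a monosubstituted alkene is epoxidised slowly and the ee of the epoxide depends on stopping at the right conversion; the ee can later be raised by crystallising 9. The fallback sets out from 2 and comes back at 3. Candida antarctica lipase B with vinyl acetate (hexane, 30 °C) acetylates the (R)-enantiomer to (R)-1-(3,4-dimethoxyphenyl)prop-2-en-1-yl acetate F1, which is separated from the unreacted (S)-alcohol. K2CO3 in MeOH gives (R)-1-(3,4-dimethoxyphenyl)prop-2-en-1-ol F2. The same Ti(OiPr)4/L-(+)-diisopropyl tartrate/tBuOOH system then serves as a matched, diastereoselective epoxidation run to full conversion, giving 3.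

Step 4 is the most exposed step: 6-endo opening, O-alkylation, translactonisation or hydroxylation on the wrong face could each divert it. The fallback builds ring B without any carbanion–epoxide step; it sets out from 2, used as its (R)-enantiomer (R)-1-(3,4-dimethoxyphenyl)prop-2-en-1-ol F2 obtained as just described, and comes back at 6.
- Acryloyl chloride and Et3N give (R)-1-(3,4-dimethoxyphenyl)prop-2-en-1-yl prop-2-enoate F3.
- Ring-closing metathesis with RuCl2(=CHPh)(PCy3)(H2IMes) (second-generation Grubbs catalyst, CH2Cl2, 40 °C) gives the butenolide (R)-5-(3,4-dimethoxyphenyl)furan-2(5H)-one F4.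
- Benzophenone-sensitised photoaddition of methanol (hydroxymethyl radical, adding trans to the aryl) gives (4S,5R)-5-(3,4-dimethoxyphenyl)-4-(hydroxymethyl)oxolan-2-one F5.
- 3,4-Dimethoxybenzoyl chloride and pyridine give [(2R,3S)-2-(3,4-dimethoxyphenyl)-5-oxooxolan-3-yl]methyl 3,4-dimethoxybenzoate F6.
- LiN(SiMe3)2 (2.2 equiv, THF, −78 → 0 °C) triggers a Baker–Venkataraman-type O-to-C acyl shift to the enolate of 6, which is hydroxylated with the oxaziridine and quenched exactly as in step 4 to reach 8.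

Step 7 is at risk because BF3 can ionise the benzylic ethers and epimerise the endo aryl. The fallback sets out from 10 and comes back at 11. Phenyl chlorothionoformate with pyridine and DMAP acylates only the anomeric hydroxyl, giving O-[(3R,3aS,6R,6aS)-6a-hydroxy-3,6-bis(3,4-dimethoxyphenyl)tetrahydro-1H,3H-furo[3,4-c]furan-1-yl] O-phenyl carbonothioate F7. Tributyltin hydride with AIBN (toluene, 80 °C, Barton–McCombie deoxygenation through the anomeric radical) then removes it under neutral conditions to give 11.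

**Further compounds**
F1 | step 2 | (R)-1-(3,4-dimethoxyphenyl)prop-2-en-1-yl acetate | CC(=O)O[C@@H](c1ccc(OC)c(OC)c1)C=C
F2 | step 2 | (R)-1-(3,4-dimethoxyphenyl)prop-2-en-1-ol | O[C@@H](c1ccc(OC)c(OC)c1)C=C
F3 | step 4 | (R)-1-(3,4-dimethoxyphenyl)prop-2-en-1-yl prop-2-enoate | C=CC(=O)O[C@@H](c1ccc(OC)c(OC)c1)C=C
F4 | step 4 | (R)-5-(3,4-dimethoxyphenyl)furan-2(5H)-one | O=C1O[C@@H](c2ccc(OC)c(OC)c2)C=C1
F5 | step 4 | (4S,5R)-5-(3,4-dimethoxyphenyl)-4-(hydroxymethyl)oxolan-2-one | O=C1O[C@@H](c2ccc(OC)c(OC)c2)[C@H](CO)C1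
F6 | step 4 | [(2R,3S)-2-(3,4-dimethoxyphenyl)-5-oxooxolan-3-yl]methyl 3,4-dimethoxybenzoate | O=C1O[C@@H](c2ccc(OC)c(OC)c2)[C@H](COC(=O)c2ccc(OC)c(OC)c2)C1
F7 | step 7 | O-[(3R,3aS,6R,6aS)-6a-hydroxy-3,6-bis(3,4-dimethoxyphenyl)tetrahydro-1H,3H-furo[3,4-c]furan-1-yl] O-phenyl carbonothioate | COc1ccc([C@H]2OC[C@H]3[C@H](c4ccc(OC)c(OC)c4)OC(OC(=S)Oc4ccccc4)[C@@]23O)cc1OC
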